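The route rests on reading C5 and C10 of ring A as the α- and β-carbons of a C4 ketone. One copper-catalysed, ligand-controlled alkenyl transfer to 3-methylcyclohex-2-enone, followed by Michael capture of the enolate, makes the C9–C10 and C5–C6 bonds and both ring-fusion stereocentres in a single flask. The precursors are the enone, a 2-alkenylalane carrying C9 and C11, and an α-silyl vinyl ketone carrying C6–C8 and C17. Ring B is then closed at C8=C9 by metathesis, the side chain is added by sulfone alkylation, and the C4 carbonyl is converted last into the quaternary carbon bearing methyl and carboxyl.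

Key step: step 2

Remark: atoms carry labdane numbers (ring A: C1–C5 and C10; ring B: C5–C10; side chain C11–C16; C17 on C8; C18 and C19 on C4; C20 on C10); the target is read as (4S,5R,10S), 13E, with the carboxyl carbon C19 axial and cis to C20.

Assumption: the antipode of the chiral imidazolinium sulfonate L (1-(2,6-diethylphenyl)-4,5-diphenyl-3-(2-sulfonatophenyl)-4,5-dihydroimidazolium inner salt) that gives the (S) quaternary centre is identified in a trial addition without the trap; the alkyne, the enone, the silyl vinyl ketone and prenol are taken as purchasable.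

Step 1
Reactants: 1 tert-butyldimethyl(prop-2-yn-1-yloxy)silane
Product: 2 diisobutyl[3-(tert-butyldimethylsilyloxy)prop-1-en-2-yl]aluminium (THF solution, used directly)
Conditions: NiCl2[Ph2P(CH2)3PPh2] (3 mol %), iBu2AlH (1.0 equiv), 1 (1.05 equiv), THF, 0 → 22 °C
Reagents that add atoms: diisobutylaluminium hydride, CC(C)C[AlH]CC(C)C
Why: Nickel-catalysed hydroalumination of a terminal alkyne with the bidentate bis(diphenylphosphino)propane ligand places aluminium on the internal carbon, so the 2-alkenylalane carrying C9, C11 and the sacrificial methylene forms directly, without a lithium intermediate that could suffer silyl migration from oxygen to carbon.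

Step 2
Reactants: 2 diisobutyl[3-(tert-butyldimethylsilyloxy)prop-1-en-2-yl]aluminium; 3 3-methylcyclohex-2-en-1-one; 4 3-(trimethylsilyl)but-3-en-2-one
Product: 8 (2R,3S)-3-[3-(tert-butyldimethylsilyloxy)prop-1-en-2-yl]-3-methyl-2-(3-oxobutyl)cyclohexan-1-one, via aluminium enolate 5 (not isolated), via lithium aluminate enolate 6 (not isolated), via C-silyl diketone 7 (not isolated)
Conditions: L (5.5 mol %), Ag2O, THF, 22 °C; Cu(OSO2CF3)2 (5 mol %); 3, then 2 (1.3 equiv), −30 → 0 °C; MeLi (1.3 equiv), −78 °C; 4 (1.5 equiv), −78 → −40 °C; aq. NH4Cl; KF (cat.), THF/H2O, 0 °C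
Reagents that add atoms: none
Why: Proposed new method: a carbene-bound monovalent copper alkenyl species formed by transmetalation from 2 adds to the β-carbon of 3 (C10), the diisobutylaluminium enolate 5 so formed is regiospecific at C5 and is turned by MeLi into the more nucleophilic aluminate 6, which adds in Michael fashion to the α-silyl vinyl ketone 4, whose silicon-stabilised adduct enolate neither equilibrates nor polymerises and loses the C-silyl group on mild hydrolysis (7 to 8). The closest known reaction types are the copper-catalysed enantioselective conjugate addition of alkenylaluminium reagents to 3-substituted cyclohexenones and the Michael trapping of regiospecific enolates from cuprate additions with α-silyl vinyl ketones; only their merger in one flask through an aluminate enolate is untested. No ring is closed; the step forms the C9–C10 and C5–C6 bonds. The quaternary centre C10 is set by the chiral ligand on copper through enantioface selection on the enone, and C5 by approach of the acceptor to the enolate face anti to the larger alkenyl group on the neighbouring C10, which places the C6 chain trans to C9. The step needs a single enolate regioisomer, secured because the enolate is born only at C5 and is trapped before proton transfer, and mono-addition to the acceptor, secured by the α-silyl group.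

Step 3
Reactants: 8 (2R,3S)-3-[3-(tert-butyldimethylsilyloxy)prop-1-en-2-yl]-3-methyl-2-(3-oxobutyl)cyclohexan-1-one
Product: 9 (2R,3S)-3-[3-(tert-butyldimethylsilyloxy)prop-1-en-2-yl]-3-methyl-2-(3-methylbut-3-en-1-yl)cyclohexan-1-one
Conditions: Ph3PCH3Br (1.15 equiv), KN(SiMe3)2 (1.1 equiv), THF, 0 °C; then 8, −78 → 0 °C
Reagents that add atoms: methyltriphenylphosphonium bromide, C[P+](c1ccccc1)(c1ccccc1)c1ccccc1.[Br-] (CH2 through its ylide)
Why: Wittig methylenation is much faster at the unhindered methyl ketone than at the ring ketone flanked by C5 and the quaternary C10, the low temperature limits enolisation and aldol closure of the 1,5-diketone, and the C4 carbonyl is deliberately kept because a methylene there would offer a competing five-membered closure onto C8 in step 4; no stereocentre is formed.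

Step 4
Reactants: 9 (2R,3S)-3-[3-(tert-butyldimethylsilyloxy)prop-1-en-2-yl]-3-methyl-2-(3-methylbut-3-en-1-yl)cyclohexan-1-one
Product: 10 (4aS,8aR)-5-[(tert-butyldimethylsilyloxy)methyl]-4a,6-dimethyl-3,4,4a,7,8,8a-hexahydronaphthalen-1(2H)-one
Conditions: [1,3-bis(2-methylphenyl)imidazolidin-2-ylidene]dichloro(2-isopropoxybenzylidene)ruthenium (7 mol %), toluene (0.005 M), 80 °C, argon sparge
Reagents that add atoms: none
Why: Ring-closing metathesis of the two 1,1-disubstituted alkenes closes the six-membered ring B with loss of ethene and gives the tetrasubstituted C8=C9 alkene, a closure for which a ruthenium carbene with small N-aryl groups is suited; the ring-fusion centres are not involved.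

Step 5
Reactants: 10 (4aS,8aR)-5-[(tert-butyldimethylsilyloxy)methyl]-4a,6-dimethyl-3,4,4a,7,8,8a-hexahydronaphthalen-1(2H)-one
Product: 11 (4aS,8aS)-5-[(tert-butyldimethylsilyloxy)methyl]-4a,6-dimethyl-1-methylidene-1,2,3,4,4a,7,8,8a-octahydronaphthalene
Conditions: Zn, CH2Br2, TiCl4, THF, −40 → 5 °C (aged reagent); then 10, CH2Cl2, 0 → 22 °C
Reagents that add atoms: dibromomethane, BrCBr
Why: Lombardo methylenation with the zinc–titanium methylene reagent is non-basic, so the ketone becomes the exocyclic alkene without epimerisation of the adjacent ring-fusion centre C5, and silyl ethers are tolerated.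

Step 6
Reactants: 11 (4aS,8aS)-5-[(tert-butyldimethylsilyloxy)methyl]-4a,6-dimethyl-1-methylidene-1,2,3,4,4a,7,8,8a-octahydronaphthalene
Product: 12 (4aS,8aS)-5-(bromomethyl)-4a,6-dimethyl-1-methylidene-1,2,3,4,4a,7,8,8a-octahydronaphthalene
Conditions: Ph3PBr2 (1.2 equiv), CH2Cl2, 0 → 22 °C; aqueous work-up, short silica plug, used at once
Reagents that add atoms: triphenylphosphine dibromide, BrP(Br)(c1ccccc1)(c1ccccc1)c1ccccc1
Why: Triphenylphosphine dibromide converts primary allylic tert-butyldimethylsilyl ethers directly into bromides through an alkoxyphosphonium ion that bromide opens at the primary carbon C11, which saves a separate desilylation and leaves the alkenes untouched.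

Step 7
Reactants: 13 3-methylbut-2-en-1-ol
Product: 14 tert-butyldimethyl[(3-methylbut-2-en-1-yl)oxy]silane
Conditions: tBuMe2SiCl, imidazole, CH2Cl2, 22 °C
Reagents that add atoms: tert-butyldimethylsilyl chloride, CC(C)(C)[Si](C)(C)Cl
Why: Standard silylation of a primary alcohol puts a base-stable group on the future C15 oxygen that will survive the carbanion, hydride and tert-butoxide steps.

Step 8
Reactants: 14 tert-butyldimethyl[(3-methylbut-2-en-1-yl)oxy]silane
Product: 15 (2E)-4-(tert-butyldimethylsilyloxy)-2-methylbut-2-en-1-ol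
Conditions: SeO2 (cat.), tBuOOH, CH2Cl2, 0 → 22 °C
Reagents that add atoms: selenium dioxide, O=[Se]=O (oxygen carrier, regenerated by tert-butyl hydroperoxide, CC(C)(C)OO)
Why: Catalytic selenium dioxide allylic oxidation (ene reaction, then [2,3]-sigmatropic shift) attacks the methyl group trans to the chain of a trisubstituted alkene, which fixes the E geometry of the future C13=C14 bond.

Step 9
Reactants: 15 (2E)-4-(tert-butyldimethylsilyloxy)-2-methylbut-2-en-1-ol
Product: 16 {[(2E)-4-bromo-3-methylbut-2-en-1-yl]oxy}(tert-butyl)dimethylsilane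
Conditions: CBr4, PPh3, CH2Cl2, 0 °C
Reagents that add atoms: tetrabromomethane, BrC(Br)(Br)Br
Why: Appel bromination converts the primary allylic alcohol to the bromide under neutral conditions without allylic transposition or loss of the silyl ether.

Step 10
Reactants: 16 {[(2E)-4-bromo-3-methylbut-2-en-1-yl]oxy}(tert-butyl)dimethylsilane
Product: 17 tert-butyldimethyl{[(2E)-3-methyl-4-(phenylsulfonyl)but-2-en-1-yl]oxy}silane
Conditions: PhSO2Na, DMF, 22 °C
Reagents that add atoms: sodium benzenesulfinate, [Na+].[O-]S(=O)c1ccccc1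
Why: Sulfinate S-alkylation (SN2 at the primary allylic bromide) gives the allylic sulfone with the alkene geometry unchanged.

Step 11
Reactants: 17 tert-butyldimethyl{[(2E)-3-methyl-4-(phenylsulfonyl)but-2-en-1-yl]oxy}silane; 12 (4aS,8aS)-5-(bromomethyl)-4a,6-dimethyl-1-methylidene-1,2,3,4,4a,7,8,8a-octahydronaphthalene
Product: 19 (4aS,8aS)-5-[(3E)-5-(tert-butyldimethylsilyloxy)-3-methyl-2-(phenylsulfonyl)pent-3-en-1-yl]-4a,6-dimethyl-1-methylidene-1,2,3,4,4a,7,8,8a-octahydronaphthalene (epimers at the sulfone carbon), via lithiated sulfone 18 (not isolated)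
Conditions: 17, n-BuLi (1.05 equiv), THF, −78 °C; then 12, −78 → −20 °C
Reagents that add atoms: none
Why: The α-sulfonyl allyl carbanion 18 alkylates at the carbon next to sulfur with the primary allylic bromide (SN2 at C11) to form C11–C12, the sulfone-bearing carbon is formed as a mixture that step 12 erases, and the exocyclic alkene stands in for the C4 carbonyl, which would tolerate neither the carbanion nor the hydride that follows.

Step 12
Reactants: 19 (4aS,8aS)-5-[(3E)-5-(tert-butyldimethylsilyloxy)-3-methyl-2-(phenylsulfonyl)pent-3-en-1-yl]-4a,6-dimethyl-1-methylidene-1,2,3,4,4a,7,8,8a-octahydronaphthalene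
Product: 20 (4aS,8aS)-5-[(3E)-5-(tert-butyldimethylsilyloxy)-3-methylpent-3-en-1-yl]-4a,6-dimethyl-1-methylidene-1,2,3,4,4a,7,8,8a-octahydronaphthalene
Conditions: PdCl2[Ph2P(CH2)3PPh2] (5 mol %), LiBHEt3 (2.5 equiv), THF, 0 °C
Reagents that add atoms: none
Why: Palladium-catalysed hydride desulfonylation of an allylic sulfone (ionisation by zerovalent palladium, hydride return to the sulfone-bearing terminus) is the established way to remove the activating group from prenyl-type sulfones with the trisubstituted alkene kept in place and E, and silyl ethers and unactivated alkenes are inert.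

Step 13
Reactants: 20 (4aS,8aS)-5-[(3E)-5-(tert-butyldimethylsilyloxy)-3-methylpent-3-en-1-yl]-4a,6-dimethyl-1-methylidene-1,2,3,4,4a,7,8,8a-octahydronaphthalene
Product: 22 {(4aS,8aS)-5-[(3E)-5-(tert-butyldimethylsilyloxy)-3-methylpent-3-en-1-yl]-4a,6-dimethyl-1,2,3,4,4a,7,8,8a-octahydronaphthalen-1-yl}methanol (C1 epimers), via alkylborane 21 (not isolated)
Conditions: 9-BBN (1.3 equiv), THF, 0 → 22 °C; then NaOH, H2O2, 0 °C
Reagents that add atoms: hydrogen peroxide, OO
Why: 9-BBN hydroborates the 1,1-disubstituted C4 methylene far faster than the tri- and tetrasubstituted alkenes and places boron on the terminal carbon, so oxidation gives the primary alcohol, and the C4 configuration formed here is irrelevant because step 15 erases it.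

Step 14
Reactants: 22 {(4aS,8aS)-5-[(3E)-5-(tert-butyldimethylsilyloxy)-3-methylpent-3-en-1-yl]-4a,6-dimethyl-1,2,3,4,4a,7,8,8a-octahydronaphthalen-1-yl}methanol
Product: 23 (4aS,8aS)-5-[(3E)-5-(tert-butyldimethylsilyloxy)-3-methylpent-3-en-1-yl]-4a,6-dimethyl-1,2,3,4,4a,7,8,8a-octahydronaphthalene-1-carbaldehyde (C1 epimers)
Conditions: Dess–Martin periodinane, NaHCO3, CH2Cl2, 0 → 22 °C
Reagents that add atoms: none
Why: Dess–Martin oxidation of a primary alcohol is neutral when buffered, stops at the aldehyde and leaves the alkenes and the silyl ether untouched.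

Step 15
Reactants: 23 (4aS,8aS)-5-[(3E)-5-(tert-butyldimethylsilyloxy)-3-methylpent-3-en-1-yl]-4a,6-dimethyl-1,2,3,4,4a,7,8,8a-octahydronaphthalene-1-carbaldehyde
Product: 25 (1S,4aS,8aR)-5-[(3E)-5-(tert-butyldimethylsilyloxy)-3-methylpent-3-en-1-yl]-1,4a,6-trimethyl-1,2,3,4,4a,7,8,8a-octahydronaphthalene-1-carbaldehyde, via potassium enolate 24 (not isolated)
Conditions: KOtBu (2 equiv), MeI (5 equiv), THF, −20 → 0 °C
Reagents that add atoms: iodomethane, CI
Why: Enolate C-methylation of an α-branched aldehyde: the planar potassium enolate 24 is attacked by iodomethane on the α face, away from the axial C10 methyl group that shields the β face in a 1,3-diaxial sense, so the new methyl group becomes equatorial and the formyl group axial (4S), as the C19 acid requires.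

Step 16
Reactants: 25 (1S,4aS,8aR)-5-[(3E)-5-(tert-butyldimethylsilyloxy)-3-methylpent-3-en-1-yl]-1,4a,6-trimethyl-1,2,3,4,4a,7,8,8a-octahydronaphthalene-1-carbaldehyde
Product: 26 (1S,4aS,8aR)-5-[(3E)-5-hydroxy-3-methylpent-3-en-1-yl]-1,4a,6-trimethyl-1,2,3,4,4a,7,8,8a-octahydronaphthalene-1-carbaldehyde
Conditions: Bu4NF, THF, 0 → 22 °C
Reagents that add atoms: none
Why: Fluoride cleavage of the primary silyl ether is selective, and the aldehyde, now quaternary and non-enolisable, is inert to the mildly basic fluoride.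

Step 17
Reactants: 26 (1S,4aS,8aR)-5-[(3E)-5-hydroxy-3-methylpent-3-en-1-yl]-1,4a,6-trimethyl-1,2,3,4,4a,7,8,8a-octahydronaphthalene-1-carbaldehyde
Product: 27 (1S,4aS,8aR)-5-[(3E)-5-acetoxy-3-methylpent-3-en-1-yl]-1,4a,6-trimethyl-1,2,3,4,4a,7,8,8a-octahydronaphthalene-1-carbaldehyde
Conditions: Ac2O, pyridine, DMAP (cat.), CH2Cl2, 0 → 22 °C
Reagents that add atoms: acetic anhydride, CC(=O)OC(C)=O
Why: Acylation of the primary allylic alcohol with acetic anhydride under nucleophilic catalysis is routine, and placing it before the oxidation avoids acetylating in the presence of a free carboxylic acid.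

Step 18
Reactants: 27 (1S,4aS,8aR)-5-[(3E)-5-acetoxy-3-methylpent-3-en-1-yl]-1,4a,6-trimethyl-1,2,3,4,4a,7,8,8a-octahydronaphthalene-1-carbaldehyde
Product: 28 (1S,4aS,8aR)-5-[(3E)-5-acetoxy-3-methylpent-3-en-1-yl]-1,4a,6-trimethyl-1,2,3,4,4a,7,8,8a-octahydronaphthalene-1-carboxylic acid
Conditions: NaClO2, NaH2PO4, 2-methylbut-2-ene (excess), tBuOH/H2O, 22 °C
Reagents that add atoms: sodium chlorite, [Na+].[O-]Cl=O
Why: Pinnick oxidation converts the hindered, non-enolisable aldehyde to the carboxylic acid near pH 4, where the allylic acetate is stable, and the large excess of 2-methylbut-2-ene removes hypochlorous acid before it can attack the alkenes; no stereocentre is affected.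

Compound list

1 | tert-butyldimethyl(prop-2-yn-1-yloxy)silane | C#CCO[Si](C)(C)C(C)(C)C | starting material
2 | diisobutyl[3-(tert-butyldimethylsilyloxy)prop-1-en-2-yl]aluminium | C=C(CO[Si](C)(C)C(C)(C)C)[Al](CC(C)C)CC(C)C | intermediate
3 | 3-methylcyclohex-2-en-1-one | CC1=CC(=O)CCC1 | starting material
4 | 3-(trimethylsilyl)but-3-en-2-one | CC(=O)C(=C)[Si](C)(C)C | starting material
5 | ({(3S)-3-[3-(tert-butyldimethylsilyloxy)prop-1-en-2-yl]-3-methylcyclohex-1-en-1-yl}oxy)diisobutylaluminium (aluminium enolate) | CC(C)C[Al](CC(C)C)OC1=C[C@@](C)(C(=C)CO[Si](C)(C)C(C)(C)C)CCC1 | intermediate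
6 | lithium methyl(diisobutyl)aluminate of the same (3S)-enolate | [Li+].C[Al-](CC(C)C)(CC(C)C)OC1=C[C@@](C)(C(=C)CO[Si](C)(C)C(C)(C)C)CCC1 | intermediate
7 | (2R,3S)-3-[3-(tert-butyldimethylsilyloxy)prop-1-en-2-yl]-3-methyl-2-[3-oxo-2-(trimethylsilyl)butyl]cyclohexan-1-one (epimers at the silyl-bearing carbon) | CC(=O)C(C[C@H]1C(=O)CCC[C@]1(C)C(=C)CO[Si](C)(C)C(C)(C)C)[Si](C)(C)C | intermediate
8 | (2R,3S)-3-[3-(tert-butyldimethylsilyloxy)prop-1-en-2-yl]-3-methyl-2-(3-oxobutyl)cyclohexan-1-one | CC(=O)CC[C@H]1C(=O)CCC[C@]1(C)C(=C)CO[Si](C)(C)C(C)(C)C | intermediate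
9 | (2R,3S)-3-[3-(tert-butyldimethylsilyloxy)prop-1-en-2-yl]-3-methyl-2-(3-methylbut-3-en-1-yl)cyclohexan-1-one | C=C(C)CC[C@H]1C(=O)CCC[C@]1(C)C(=C)CO[Si](C)(C)C(C)(C)C | intermediate
10 | (4aS,8aR)-5-[(tert-butyldimethylsilyloxy)methyl]-4a,6-dimethyl-3,4,4a,7,8,8a-hexahydronaphthalen-1(2H)-one | CC(C)(C)[Si](C)(C)OCC1=C(C)CC[C@H]2C(=O)CCC[C@]12C | intermediate
11 | (4aS,8aS)-5-[(tert-butyldimethylsilyloxy)methyl]-4a,6-dimethyl-1-methylidene-1,2,3,4,4a,7,8,8a-octahydronaphthalene | CC(C)(C)[Si](C)(C)OCC1=C(C)CC[C@H]2C(=C)CCC[C@]12C | intermediate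
12 | (4aS,8aS)-5-(bromomethyl)-4a,6-dimethyl-1-methylidene-1,2,3,4,4a,7,8,8a-octahydronaphthalene | BrCC1=C(C)CC[C@H]2C(=C)CCC[C@]12C | intermediate
13 | 3-methylbut-2-en-1-ol | CC(C)=CCO | starting material
14 | tert-butyldimethyl[(3-methylbut-2-en-1-yl)oxy]silane | CC(C)=CCO[Si](C)(C)C(C)(C)C | intermediate
15 | (2E)-4-(tert-butyldimethylsilyloxy)-2-methylbut-2-en-1-ol | CC(C)(C)[Si](C)(C)OC/C=C(\C)CO | intermediate
16 | {[(2E)-4-bromo-3-methylbut-2-en-1-yl]oxy}(tert-butyl)dimethylsilane | CC(C)(C)[Si](C)(C)OC/C=C(\C)CBr | intermediate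
17 | tert-butyldimethyl{[(2E)-3-methyl-4-(phenylsulfonyl)but-2-en-1-yl]oxy}silane | CC(C)(C)[Si](C)(C)OC/C=C(\C)CS(=O)(=O)c1ccccc1 | intermediate
18 | α-lithio derivative of 17 (lithium on the carbon next to sulfur) | CC(C)(C)[Si](C)(C)OC/C=C(\C)C([Li])S(=O)(=O)c1ccccc1 | intermediate
19 | (4aS,8aS)-5-[(3E)-5-(tert-butyldimethylsilyloxy)-3-methyl-2-(phenylsulfonyl)pent-3-en-1-yl]-4a,6-dimethyl-1-methylidene-1,2,3,4,4a,7,8,8a-octahydronaphthalene (epimers at the sulfone carbon) | CC(C)(C)[Si](C)(C)OC/C=C(\C)C(CC1=C(C)CC[C@H]2C(=C)CCC[C@]12C)S(=O)(=O)c1ccccc1 | intermediate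
20 | (4aS,8aS)-5-[(3E)-5-(tert-butyldimethylsilyloxy)-3-methylpent-3-en-1-yl]-4a,6-dimethyl-1-methylidene-1,2,3,4,4a,7,8,8a-octahydronaphthalene | CC(C)(C)[Si](C)(C)OC/C=C(\C)CCC1=C(C)CC[C@H]2C(=C)CCC[C@]12C | intermediate
21 | B-alkyl-9-borabicyclo[3.3.1]nonane from 20 (boron on the former methylidene carbon, C1 epimers) | CC(C)(C)[Si](C)(C)OC/C=C(\C)CCC1=C(C)CC[C@H]2C(CB3C4CCCC3CCC4)CCC[C@]12C | intermediate
22 | {(4aS,8aS)-5-[(3E)-5-(tert-butyldimethylsilyloxy)-3-methylpent-3-en-1-yl]-4a,6-dimethyl-1,2,3,4,4a,7,8,8a-octahydronaphthalen-1-yl}methanol (C1 epimers) | CC(C)(C)[Si](C)(C)OC/C=C(\C)CCC1=C(C)CC[C@H]2C(CO)CCC[C@]12C | intermediate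
23 | (4aS,8aS)-5-[(3E)-5-(tert-butyldimethylsilyloxy)-3-methylpent-3-en-1-yl]-4a,6-dimethyl-1,2,3,4,4a,7,8,8a-octahydronaphthalene-1-carbaldehyde (C1 epimers) | CC(C)(C)[Si](C)(C)OC/C=C(\C)CCC1=C(C)CC[C@H]2C(C=O)CCC[C@]12C | intermediate
24 | potassium enolate of 23 | CC(C)(C)[Si](C)(C)OC/C=C(\C)CCC1=C(C)CC[C@H]2C(=C[O-])CCC[C@]12C.[K+] | intermediate
25 | (1S,4aS,8aR)-5-[(3E)-5-(tert-butyldimethylsilyloxy)-3-methylpent-3-en-1-yl]-1,4a,6-trimethyl-1,2,3,4,4a,7,8,8a-octahydronaphthalene-1-carbaldehyde | CC(C)(C)[Si](C)(C)OC/C=C(\C)CCC1=C(C)CC[C@H]2[C@@](C)(C=O)CCC[C@]12C | intermediate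
26 | (1S,4aS,8aR)-5-[(3E)-5-hydroxy-3-methylpent-3-en-1-yl]-1,4a,6-trimethyl-1,2,3,4,4a,7,8,8a-octahydronaphthalene-1-carbaldehyde | OC/C=C(\C)CCC1=C(C)CC[C@H]2[C@@](C)(C=O)CCC[C@]12C | intermediate
27 | (1S,4aS,8aR)-5-[(3E)-5-acetoxy-3-methylpent-3-en-1-yl]-1,4a,6-trimethyl-1,2,3,4,4a,7,8,8a-octahydronaphthalene-1-carbaldehyde | CC(=O)OC/C=C(\C)CCC1=C(C)CC[C@H]2[C@@](C)(C=O)CCC[C@]12C | intermediate
28 | (1S,4aS,8aR)-5-[(3E)-5-acetoxy-3-methylpent-3-en-1-yl]-1,4a,6-trimethyl-1,2,3,4,4a,7,8,8a-octahydronaphthalene-1-carboxylic acid (15-acetoxylabda-8,13E-dien-19-oic acid) | CC(=O)OC/C=C(\C)CCC1=C(C)CC[C@H]2[C@@](C)(C(=O)O)CCC[C@]12C | target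

Total step count: 18 (14 in the main line, 4 for the sulfone fragment).
Longest linear sequence: 14 steps (steps 1–6 and 11–18, from 1 to 28).

Steps most likely to fail

1. Step 2 (proposed new method). What may go wrong: transfer of an alkyl or alkenyl group from the aluminate to the vinyl ketone instead of enolate addition, proton exchange that consumes the enolate before the C5–C6 bond forms, or weak facial discrimination at C5 between the methyl and alkenyl groups on C10. The fallback uses known chemistry and sets out from 2 and 3. The copper-catalysed addition is run alone and the aluminium enolate is silylated (Me3SiOSO2CF3, Et3N) to give the isolable silyl enol ether tert-butyldimethyl({2-[(1S)-1-methyl-3-(trimethylsilyloxy)cyclohex-2-en-1-yl]prop-2-en-1-yl}oxy)silane F1. MeLi in THF then releases the lithium enolate regiospecifically; it is added to 4 at −78 °C and the adduct is desilylated as before, so the route is rejoined at 8. A C5 epimer, should it form, can be separated at 8 and re-equilibrated with base, because C5 is α to the ketone.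

2. Step 4. What may go wrong: slow closure onto the hindered C9 alkene beside the quaternary C10, so that intermolecular metathesis through the C8 alkene and catalyst decay take over. The fallback sets out from 9. The silyl group is removed (Bu4NF, THF) to give (2R,3S)-3-(3-hydroxyprop-1-en-2-yl)-3-methyl-2-(3-methylbut-3-en-1-yl)cyclohexan-1-one F2, whose small free allylic hydroxyl group is known to speed metathesis at the neighbouring alkene (any lactol with the C4 ketone is in equilibrium with the open form). Ring closure with the same ruthenium carbene gives (4aS,8aR)-5-(hydroxymethyl)-4a,6-dimethyl-3,4,4a,7,8,8a-hexahydronaphthalen-1(2H)-one F3. Lombardo methylenation gives [(4aS,8aS)-2,8a-dimethyl-5-methylidene-3,4,4a,5,6,7,8,8a-octahydronaphthalen-1-yl]methanol F4, and Appel bromination (CBr4, PPh3) returns to the route at 12.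

3. Step 12. What may go wrong: hydride return to C14 instead of C12, or syn–anti exchange in the allylpalladium intermediate, leading to migration or E/Z scrambling of the C13=C14 alkene; a palladium hydride could also isomerise the exocyclic alkene. The fallback sets out from 12 and builds the alkene after the C11–C12 bond by syn-carbometalation. Alkylation of 12 with the lithium derivative of 1-(trimethylsilyl)propyne (n-BuLi, THF, −78 °C) gives (4aS,8aS)-4a,6-dimethyl-1-methylidene-5-[4-(trimethylsilyl)but-3-yn-1-yl]-1,2,3,4,4a,7,8,8a-octahydronaphthalene F5. K2CO3 in MeOH removes the C-silyl group to give (4aS,8aS)-5-(but-3-yn-1-yl)-4a,6-dimethyl-1-methylidene-1,2,3,4,4a,7,8,8a-octahydronaphthalene F6. Zirconium-catalysed methylalumination (AlMe3, ZrCl2(C5H5)2, CH2Cl2; then n-BuLi and paraformaldehyde) gives (2E)-5-[(4aS,8aS)-2,8a-dimethyl-5-methylidene-3,4,4a,5,6,7,8,8a-octahydronaphthalen-1-yl]-3-methylpent-2-en-1-ol F7, and silylation (tBuMe2SiCl, imidazole) returns to the route at 20.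

Further compounds

F1 | step 2 | tert-butyldimethyl({2-[(1S)-1-methyl-3-(trimethylsilyloxy)cyclohex-2-en-1-yl]prop-2-en-1-yl}oxy)silane | C[Si](C)(C)OC1=C[C@@](C)(C(=C)CO[Si](C)(C)C(C)(C)C)CCC1
F2 | step 4 | (2R,3S)-3-(3-hydroxyprop-1-en-2-yl)-3-methyl-2-(3-methylbut-3-en-1-yl)cyclohexan-1-one | C=C(C)CC[C@H]1C(=O)CCC[C@]1(C)C(=C)CO
F3 | step 4 | (4aS,8aR)-5-(hydroxymethyl)-4a,6-dimethyl-3,4,4a,7,8,8a-hexahydronaphthalen-1(2H)-one | OCC1=C(C)CC[C@H]2C(=O)CCC[C@]12C
F4 | step 4 | [(4aS,8aS)-2,8a-dimethyl-5-methylidene-3,4,4a,5,6,7,8,8a-octahydronaphthalen-1-yl]methanol | OCC1=C(C)CC[C@H]2C(=C)CCC[C@]12C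
F5 | step 12 | (4aS,8aS)-4a,6-dimethyl-1-methylidene-5-[4-(trimethylsilyl)but-3-yn-1-yl]-1,2,3,4,4a,7,8,8a-octahydronaphthalene | C[Si](C)(C)C#CCCC1=C(C)CC[C@H]2C(=C)CCC[C@]12C
F6 | step 12 | (4aS,8aS)-5-(but-3-yn-1-yl)-4a,6-dimethyl-1-methylidene-1,2,3,4,4a,7,8,8a-octahydronaphthalene | C#CCCC1=C(C)CC[C@H]2C(=C)CCC[C@]12C
F7 | step 12 | (2E)-5-[(4aS,8aS)-2,8a-dimethyl-5-methylidene-3,4,4a,5,6,7,8,8a-octahydronaphthalen-1-yl]-3-methylpent-2-en-1-ol | OC/C=C(\C)CCC1=C(C)CC[C@H]2C(=C)CCC[C@]12C
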